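**Retrosynthetic overview**
1. Feature: ring A (C4a, C5, C6, C7, C8, C8a) bears oxygen on C5, C7 and C8a in 1,3,5-alternation and the C4 carbonyl on C4a. It is therefore an acylphloroglucinol, the aromatic form of a folded tetraketide.
2. Ring C is cut at C2 (one carbon from DMF dimethyl acetal) back to the 2,4,6-trihydroxyphenyl benzyl ketone. Ring A is then opened at C4a–C8a by a retro-Claisen cut to a linear 3,5,7-triketo ester carrying rings B and D on its C8.
3. The chain is cut at C6–C7 into the trianion of methyl 3,5-dioxohexanoate (from dehydroacetic acid) and the arylacetic Weinreb amide. The amide is preferred to the methyl ester because the benzylic CH2 is acidic.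
4. The amide comes from 3,4-dihydroxybenzaldehyde by 4-O-propargylation, MOM protection, aromatic Claisen closure of ring D, and one-carbon homologation with TosMIC.
5. Order of rings: B (bought), D (step 3), A (step 9), C (step 10). MOM removal ends the route.

Key step: step 9

Remark: isoflavone numbering is used for rings A and C, and chain numbering (C1 ester to C8) for the open precursor. The target has no stereocentre. Polycarbonyl compounds are drawn as keto forms although they are largely enolised.

Step 1
Reactants: 1 3,4-dihydroxybenzaldehyde; 2 3-chloro-3-methylbut-1-yne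
Product: 3 3-hydroxy-4-[(2-methylbut-3-yn-2-yl)oxy]benzaldehyde
Conditions: 2 (1.2 equiv), DBU (1.2 equiv), CuCl2·2H2O (1 mol %), MeCN, 0 °C to rt, N2
Reagents that add atoms: none
Why: Copper-catalysed propargylic O-alkylation, in which about one equivalent of base ionises only the 4-OH (para to the formyl group and clearly the more acidic phenol), so the tertiary propargyl unit should land on O4 and leave the 3-OH free.

Step 2
Reactants: 3 3-hydroxy-4-[(2-methylbut-3-yn-2-yl)oxy]benzaldehyde
Product: 4 3-(methoxymethoxy)-4-[(2-methylbut-3-yn-2-yl)oxy]benzaldehyde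
Conditions: MOMCl (1.5 equiv), i-Pr2NEt (2 equiv), CH2Cl2, 0 °C to rt
Reagents that add atoms: chloromethyl methyl ether, COCCl
Why: Standard O-alkylation of a phenol to its MOM acetal, which removes the acidic and oxidisable catechol OH before the carbanion steps and the strongly basic ring closure.

Step 3
Reactants: 4 3-(methoxymethoxy)-4-[(2-methylbut-3-yn-2-yl)oxy]benzaldehyde
Product: 6 8-(methoxymethoxy)-2,2-dimethyl-2H-chromene-6-carbaldehyde, via ortho-allenylphenol 5 (not isolated)
Conditions: N,N-diethylaniline, 190 °C, N2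
Reagents that add atoms: none
Why: Aromatic propargyl Claisen rearrangement, in which the [3,3] shift can only reach C5 because C3 carries the OMOM group, and rearomatisation to 5, a 1,5-hydrogen shift and an oxa-6π electrocyclisation then close ring D.

Step 4
Reactants: 6 8-(methoxymethoxy)-2,2-dimethyl-2H-chromene-6-carbaldehyde
Product: 8 [8-(methoxymethoxy)-2,2-dimethyl-2H-chromen-6-yl]acetonitrile, via tosylvinylformamide 7 (not isolated)
Conditions: TosMIC (1.2 equiv), t-BuOK (2.4 equiv), DME, −50 to −30 °C; then MeOH, reflux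
Reagents that add atoms: p-toluenesulfonylmethyl isocyanide (TosMIC), Cc1ccc(cc1)S(=O)(=O)C[N+]#[C-]
Why: van Leusen reductive cyanation, in which the TosMIC anion adds to the aldehyde in the cold, the oxazoline opens to 7, and hot methanol removes the formyl group and expels sulfinate, all under basic conditions that spare the MOM ether and the chromene.

Step 5
Reactants: 8 [8-(methoxymethoxy)-2,2-dimethyl-2H-chromen-6-yl]acetonitrile
Product: 9 [8-(methoxymethoxy)-2,2-dimethyl-2H-chromen-6-yl]acetic acid
Conditions: KOH (4 M aq), EtOH, reflux, N2; then 1 M HCl to pH 4, 0 °C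
Reagents that add atoms: potassium hydroxide, [K+].[OH-]; water, O
Why: Alkaline nitrile hydrolysis, chosen over acid alcoholysis because the MOM ether and the chromene double bond tolerate hot hydroxide but not hot mineral acid.

Step 6
Reactants: 9 [8-(methoxymethoxy)-2,2-dimethyl-2H-chromen-6-yl]acetic acid
Product: 11 N-methoxy-N-methyl-2-[8-(methoxymethoxy)-2,2-dimethyl-2H-chromen-6-yl]acetamide, via acyl imidazole 10 (not isolated)
Conditions: CDI (1.2 equiv), CH2Cl2, rt; then MeNH(OMe)·HCl (1.5 equiv), rt
Reagents that add atoms: N,O-dimethylhydroxylamine hydrochloride, CNOC.Cl; 1,1'-carbonyldiimidazole, O=C(n1ccnc1)n1ccnc1 (imidazolyl group of 10 only)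
Why: Amide formation through CDI activation runs close to neutrality and should give the Weinreb amide that serves as acyl donor in step 8.

Step 7
Reactants: 12 3-acetyl-4-hydroxy-6-methyl-2H-pyran-2-one (dehydroacetic acid)
Product: 13 methyl 3,5-dioxohexanoate
Conditions: Mg(OMe)2 (commercial solution, 2 equiv), MeOH, reflux; then cold 2 M HCl
Reagents that add atoms: magnesium methoxide, [Mg+2].C[O-].C[O-]; methanol, CO
Why: Lactone methanolysis combined with retro-Claisen deacetylation, in which methoxide opens the pyranone at C2 and removes the 3-acetyl group while the magnesium chelate of the 3,5-diketo ester resists further cleavage.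

Step 8
Reactants: 11 N-methoxy-N-methyl-2-[8-(methoxymethoxy)-2,2-dimethyl-2H-chromen-6-yl]acetamide; 13 methyl 3,5-dioxohexanoate
Product: 15 methyl 8-[8-(methoxymethoxy)-2,2-dimethyl-2H-chromen-6-yl]-3,5,7-trioxooctanoate, via trilithio trianion 14 (not isolated)
Conditions: 13 (2 equiv), LDA (commercial solution, 6.1 equiv), THF, −78 to 0 °C; then 11, −78 to −20 °C; AcOH quench at −78 °C, pH 4 buffer; quick filtration through acid-washed silica, used at once
Reagents that add atoms: lithium diisopropylamide, [Li+].CC(C)[N-]C(C)C (lithium of 14 only)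
Why: Polyanion acylation in the manner of a Weinreb ketone synthesis, in which the last-formed terminal carbanion of 14 is the most nucleophilic site, and the amide replaces the methyl arylacetate because its benzylic protons are less acidic and its chelated adduct holds until the quench, so neither the donor nor the freed tetracarbonyl product should consume the trianion by proton transfer.

Step 9
Reactants: 15 methyl 8-[8-(methoxymethoxy)-2,2-dimethyl-2H-chromen-6-yl]-3,5,7-trioxooctanoate
Product: 17 2-[8-(methoxymethoxy)-2,2-dimethyl-2H-chromen-6-yl]-1-(2,4,6-trihydroxyphenyl)ethanone, via acylcyclohexanetrione 16 (not isolated)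
Conditions: KOH (2 M in MeOH, 10 equiv), degassed MeOH, 0 °C to rt, N2; then cold 1 M HCl to pH 4–5
Reagents that add atoms: none
Why: With a large excess of methanolic KOH, 15 is multiply deprotonated, so each of the carbonyls C3, C5 and C7 sits in an enolate and no longer accepts nucleophiles, which leaves ester carbon C1 as the sole acceptor. Chain carbon C6 attacks C1, methoxide departs, and trione 16 tautomerises at once to the phenoxide of 17, so the C4a–C8a bond is made and the oxygens of C5, C7 and C8a arrive already in place. This is an intramolecular Claisen (Dieckmann-type) condensation, the known base-induced cyclisation of 3,5,7-triketo esters to acylphloroglucinols. Ring A closes in the 6-(enolexo)-exo-trig mode, the C6=C7 enolate adding to the ester C=O whose oxygen stays outside the new ring. No stereocentre is formed. The step needs the Claisen closure to beat the aldol closures C2 to C7 and C8 to C3 and to beat loss of the ester: the high base strength keeps every ketone enolised, methoxide attack on a methyl ester is degenerate, irreversible aromatisation drains the Claisen channel, and the aryl group on C8 is only a bystander.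

Step 10
Reactants: 17 2-[8-(methoxymethoxy)-2,2-dimethyl-2H-chromen-6-yl]-1-(2,4,6-trihydroxyphenyl)ethanone
Product: 19 5,7-dihydroxy-3-[8-(methoxymethoxy)-2,2-dimethyl-2H-chromen-6-yl]-4H-chromen-4-one, via enaminone 18 (not isolated)
Conditions: Me2NCH(OMe)2 (2.5 equiv), THF, 60 °C
Reagents that add atoms: N,N-dimethylformamide dimethyl acetal, COC(OC)N(C)C
Why: Standard deoxybenzoin-to-isoflavone closure, in which aminomethylenation of the doubly activated benzylic CH2 gives 18 and an ortho phenol then displaces dimethylamine by addition–elimination to install C2 and ring C, the two ortho OH groups being equivalent so that only one product can result.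

Step 11
Reactants: 19 5,7-dihydroxy-3-[8-(methoxymethoxy)-2,2-dimethyl-2H-chromen-6-yl]-4H-chromen-4-one
Product: 20 semilicoisoflavone B
Conditions: HCl (cat., about 0.5 M), MeOH, 40 °C
Reagents that add atoms: none
Why: Acid-catalysed acetal exchange with methanol should remove the MOM group at a temperature at which the 2,2-dimethylchromene double bond is not yet protonated to a useful extent.

**Compound list**
1 | 3,4-dihydroxybenzaldehyde | O=Cc1ccc(O)c(O)c1 | starting material
2 | 3-chloro-3-methylbut-1-yne | C#CC(C)(C)Cl | starting material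
3 | 3-hydroxy-4-[(2-methylbut-3-yn-2-yl)oxy]benzaldehyde | O=Cc1ccc(OC(C)(C)C#C)c(O)c1 | intermediate
4 | 3-(methoxymethoxy)-4-[(2-methylbut-3-yn-2-yl)oxy]benzaldehyde | O=Cc1ccc(OC(C)(C)C#C)c(OCOC)c1 | intermediate
5 | 4-hydroxy-3-(methoxymethoxy)-5-(3-methylbuta-1,2-dien-1-yl)benzaldehyde | O=Cc1cc(C=C=C(C)C)c(O)c(OCOC)c1 | intermediate (not isolated)
6 | 8-(methoxymethoxy)-2,2-dimethyl-2H-chromene-6-carbaldehyde | COCOc1cc(C=O)cc2C=CC(C)(C)Oc12 | intermediate
7 | N-{2-[8-(methoxymethoxy)-2,2-dimethyl-2H-chromen-6-yl]-1-[(4-methylphenyl)sulfonyl]ethenyl}formamide (alkene geometry not defined) | COCOc1cc(C=C(NC=O)S(=O)(=O)c3ccc(C)cc3)cc2C=CC(C)(C)Oc12 | intermediate (not isolated)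
8 | [8-(methoxymethoxy)-2,2-dimethyl-2H-chromen-6-yl]acetonitrile | COCOc1cc(CC#N)cc2C=CC(C)(C)Oc12 | intermediate
9 | [8-(methoxymethoxy)-2,2-dimethyl-2H-chromen-6-yl]acetic acid | COCOc1cc(CC(=O)O)cc2C=CC(C)(C)Oc12 | intermediate
10 | 1-(1H-imidazol-1-yl)-2-[8-(methoxymethoxy)-2,2-dimethyl-2H-chromen-6-yl]ethanone | COCOc1cc(CC(=O)n3ccnc3)cc2C=CC(C)(C)Oc12 | intermediate (not isolated)
11 | N-methoxy-N-methyl-2-[8-(methoxymethoxy)-2,2-dimethyl-2H-chromen-6-yl]acetamide | COCOc1cc(CC(=O)N(C)OC)cc2C=CC(C)(C)Oc12 | intermediate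
12 | 3-acetyl-4-hydroxy-6-methyl-2H-pyran-2-one (dehydroacetic acid) | CC(=O)C1=C(O)C=C(C)OC1=O | starting material
13 | methyl 3,5-dioxohexanoate | COC(=O)CC(=O)CC(C)=O | intermediate
14 | trilithium trianion of methyl 3,5-dioxohexanoate | [Li+].[Li+].[Li+].C=C([O-])C=C([O-])C=C([O-])OC | intermediate (not isolated)
15 | methyl 8-[8-(methoxymethoxy)-2,2-dimethyl-2H-chromen-6-yl]-3,5,7-trioxooctanoate | COCOc1cc(CC(=O)CC(=O)CC(=O)CC(=O)OC)cc2C=CC(C)(C)Oc12 | intermediate (key-step precursor)
16 | 2-{[8-(methoxymethoxy)-2,2-dimethyl-2H-chromen-6-yl]acetyl}cyclohexane-1,3,5-trione | COCOc1cc(CC(=O)C3C(=O)CC(=O)CC3=O)cc2C=CC(C)(C)Oc12 | intermediate (not isolated)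
17 | 2-[8-(methoxymethoxy)-2,2-dimethyl-2H-chromen-6-yl]-1-(2,4,6-trihydroxyphenyl)ethanone | COCOc1cc(CC(=O)c3c(O)cc(O)cc3O)cc2C=CC(C)(C)Oc12 | intermediate (key-step product)
18 | 3-(dimethylamino)-2-[8-(methoxymethoxy)-2,2-dimethyl-2H-chromen-6-yl]-1-(2,4,6-trihydroxyphenyl)prop-2-en-1-one (alkene geometry not defined) | COCOc1cc(C(=CN(C)C)C(=O)c3c(O)cc(O)cc3O)cc2C=CC(C)(C)Oc12 | intermediate (not isolated)
19 | 5,7-dihydroxy-3-[8-(methoxymethoxy)-2,2-dimethyl-2H-chromen-6-yl]-4H-chromen-4-one | COCOc1cc(-c3coc4cc(O)cc(O)c4c3=O)cc2C=CC(C)(C)Oc12 | intermediate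
20 | semilicoisoflavone B, 5,7-dihydroxy-3-(8-hydroxy-2,2-dimethyl-2H-chromen-6-yl)-4H-chromen-4-one | CC1(C)C=Cc2cc(-c3coc4cc(O)cc(O)c4c3=O)cc(O)c2O1 | target

**Step count**
Total step count: 11.
Longest linear sequence: 10 (steps 1–6 and 8–11). Step 7 is a one-step side branch.

**Steps most likely to fail**

**Step 9 (key step).**
- Risk: the aldol closures (C2 onto C7, C8 onto C3), saponification of the ester, or retro-Claisen cleavage of the chain may outrun the Claisen closure.
- Fallback: form the aryl ketone bond C4–C4a by aryllithium acylation instead of folding the chain. It sets out from 11.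
- Phloroglucinol is protected (MOMCl, i-Pr2NEt, CH2Cl2) as 1,3,5-tris(methoxymethoxy)benzene F1.
- n-BuLi (THF, 0 °C) metalates F1 between two OMOM groups to give 2,4,6-tris(methoxymethoxy)phenyllithium F2.
- Addition of F2 to 11 at −78 °C should give 2-[8-(methoxymethoxy)-2,2-dimethyl-2H-chromen-6-yl]-1-[2,4,6-tris(methoxymethoxy)phenyl]ethanone F3.
- DMF dimethyl acetal (toluene, 100 °C) converts F3 into the enaminone 3-(dimethylamino)-2-[8-(methoxymethoxy)-2,2-dimethyl-2H-chromen-6-yl]-1-[2,4,6-tris(methoxymethoxy)phenyl]prop-2-en-1-one F4.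
- HCl in MeOH (50 °C) strips all four MOM groups, and a freed ortho phenol closes ring C. The fallback comes back to the route at 20.

**Step 8.**
- Risk: proton transfer from the benzylic CH2 of the amide to the trianion may take the place of carbonyl addition, and the tetracarbonyl product may cyclise prematurely during work-up.
- Fallback: replace acyl substitution by aldehyde addition followed by oxidation, because addition to an aldehyde at −78 °C is much faster than its enolisation. It sets out from 11.
- DIBAL-H (THF, −78 °C) gives [8-(methoxymethoxy)-2,2-dimethyl-2H-chromen-6-yl]acetaldehyde F5.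
- F5 is added at once to trianion 14 at −78 °C to give racemic methyl 7-hydroxy-8-[8-(methoxymethoxy)-2,2-dimethyl-2H-chromen-6-yl]-3,5-dioxooctanoate F6.
- Dess–Martin periodinane (NaHCO3, CH2Cl2, 0 °C) oxidises the carbinol, which erases its stereocentre. The fallback comes back to the route at 15.

**Step 10.**
- Risk: O-methylation of the acidic ring A phenols by the acetal, and sluggish aminomethylenation of the phenoxide-rich ketone, may compete with ring closure.
- Fallback: mask the two phenols that are not needed before C2 is inserted. It sets out from 17.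
- MOMCl (2.2 equiv, i-Pr2NEt, CH2Cl2, 0 °C) leaves one chelated ortho OH free. This gives 1-[2-hydroxy-4,6-bis(methoxymethoxy)phenyl]-2-[8-(methoxymethoxy)-2,2-dimethyl-2H-chromen-6-yl]ethanone F7.
- DMF dimethyl acetal (toluene, 90 °C) then closes ring C to 5,7-bis(methoxymethoxy)-3-[8-(methoxymethoxy)-2,2-dimethyl-2H-chromen-6-yl]-4H-chromen-4-one F8.
- HCl in MeOH (45 °C) removes all three MOM groups. The fallback comes back to the route at 20.

**Further compounds**
F1 | step 9 | 1,3,5-tris(methoxymethoxy)benzene | COCOc1cc(OCOC)cc(OCOC)c1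
F2 | step 9 | 2,4,6-tris(methoxymethoxy)phenyllithium | [Li]c1c(OCOC)cc(OCOC)cc1OCOC
F3 | step 9 | 2-[8-(methoxymethoxy)-2,2-dimethyl-2H-chromen-6-yl]-1-[2,4,6-tris(methoxymethoxy)phenyl]ethanone | COCOc1cc(CC(=O)c3c(OCOC)cc(OCOC)cc3OCOC)cc2C=CC(C)(C)Oc12
F4 | step 9 | 3-(dimethylamino)-2-[8-(methoxymethoxy)-2,2-dimethyl-2H-chromen-6-yl]-1-[2,4,6-tris(methoxymethoxy)phenyl]prop-2-en-1-one | COCOc1cc(C(=CN(C)C)C(=O)c3c(OCOC)cc(OCOC)cc3OCOC)cc2C=CC(C)(C)Oc12
F5 | step 8 | [8-(methoxymethoxy)-2,2-dimethyl-2H-chromen-6-yl]acetaldehyde | COCOc1cc(CC=O)cc2C=CC(C)(C)Oc12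
F6 | step 8 | methyl 7-hydroxy-8-[8-(methoxymethoxy)-2,2-dimethyl-2H-chromen-6-yl]-3,5-dioxooctanoate (racemic) | COCOc1cc(CC(O)CC(=O)CC(=O)CC(=O)OC)cc2C=CC(C)(C)Oc12
F7 | step 10 | 1-[2-hydroxy-4,6-bis(methoxymethoxy)phenyl]-2-[8-(methoxymethoxy)-2,2-dimethyl-2H-chromen-6-yl]ethanone | COCOc1cc(CC(=O)c3c(O)cc(OCOC)cc3OCOC)cc2C=CC(C)(C)Oc12
F8 | step 10 | 5,7-bis(methoxymethoxy)-3-[8-(methoxymethoxy)-2,2-dimethyl-2H-chromen-6-yl]-4H-chromen-4-one | COCOc1cc(-c3coc4cc(OCOC)cc(OCOC)c4c3=O)cc2C=CC(C)(C)Oc12
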